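**Route outline**

- Retrosynthesis: the C1–H bond is cut first (carbinol back to the aryl ketone). The methyl carbon on C3 (C4) is then reconnected to C1, which folds the chain C1–C2–C3–C4 into 1,3-bis(2,4,5-trimethoxyphenyl)cyclobutan-1-ol.
- Enabling feature: C1, C2, C3 and C4 are the four corners of a cyclobutane that lacks only the C1–C4 bond. The cyclobutanol has a mirror plane through C1 and C3, so its two C1–CH2 bonds are enantiotopic.
- Further cuts: the aryl–C1 bond (aryllithium plus 3-arylcyclobutanone), then two opposite ring bonds (carbonyl carbon to styrene CH2, CCl2 carbon to benzylic carbon; dichloroketene plus 2,4,5-trimethoxystyrene), then the styrene C=C (methylenation of the aldehyde).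
- Forward: Wittig olefination, [2+2] cycloaddition (closes the only ring, the cyclobutane), dechlorination, aryllithium addition to the ring carbonyl, enantioselective iridium-catalysed ring opening to the 1,3-diarylbutan-1-one, ketone reduction.
- Stereochemistry: C3 (S) comes from the chiral bisphosphine on iridium choosing one of the enantiotopic ring bonds. C1 (R) comes from an oxazaborolidine-controlled borane reduction, independent of C3.

Key step: step 5

Remark: chain atoms are numbered C1 (carbinol carbon), C2 (CH2), C3 (benzylic CH) and C4 (methyl carbon on C3).
Remark: the sense of induction of the ring-opening catalyst cannot be fixed with certainty on paper; the (S)-ligand is written, and its mirror image is to be used should a pilot run deliver the R ketone.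
Remark: catalyst-bound species and metal or boron alkoxides present before work-up are described in words and carry no compound number.

**Step 1**
Reactants: 1 2,4,5-trimethoxybenzaldehyde; 2 methyltriphenylphosphonium bromide
Product: 4 2,4,5-trimethoxystyrene, via methylenetriphenylphosphorane 3 (not isolated)
Conditions: KOtBu, THF, 0 °C; then 1, 0 °C to rt
Reagents that add atoms: none
Why: Wittig methylenation of an aromatic aldehyde with the non-stabilised ylide is routine and leaves the three methyl ethers untouched, and the oligomerisation-prone styrene is to be kept cold with a trace of BHT and used at once.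

**Step 2**
Reactants: 4 2,4,5-trimethoxystyrene; 5 trichloroacetyl chloride
Product: 7 racemic 2,2-dichloro-3-(2,4,5-trimethoxyphenyl)cyclobutan-1-one, via dichloroketene 6 (not isolated)
Conditions: activated Zn dust, Et2O/DME, slow addition of 5, ultrasound, 15–20 °C
Reagents that add atoms: none
Why: Thermal ketene–alkene [2+2] cycloaddition of dichloroketene (released from the acid chloride by zinc) with an electron-rich styrene joins the ketene carbonyl carbon to the terminal CH2 and the CCl2 carbon to the benzylic carbon, DME ties up the ZnCl2 that would otherwise start cationic oligomerisation, and the one stereocentre formed is racemic and ceases to be stereogenic after step 3.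

**Step 3**
Reactants: 7 racemic 2,2-dichloro-3-(2,4,5-trimethoxyphenyl)cyclobutan-1-one
Product: 9 3-(2,4,5-trimethoxyphenyl)cyclobutan-1-one, via monochlorocyclobutanone 8 (not isolated)
Conditions: Zn dust, AcOH, rt to 50 °C
Reagents that add atoms: none
Why: Stepwise zinc reduction of the two α-carbon–chlorine bonds in acetic acid is the standard follow-up to a dichloroketene cycloaddition, spares the ketone and the aryl ethers, and gives an achiral ketone with a mirror plane through the carbonyl carbon and C3.

**Step 4**
Reactants: 10 1-bromo-2,4,5-trimethoxybenzene; 9 3-(2,4,5-trimethoxyphenyl)cyclobutan-1-one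
Product: 12 cis-1,3-bis(2,4,5-trimethoxyphenyl)cyclobutan-1-ol (hydroxyl cis to the 3-aryl group; achiral), via aryllithium 11 (not isolated)
Conditions: n-BuLi, THF, −78 °C; then 9, −78 to −30 °C; H2O quench
Reagents that add atoms: none
Why: Bromine–lithium exchange followed by 1,2-addition of the aryllithium to the strained, electrophilic cyclobutanone should occur on the face of the puckered ring anti to the 3-aryl group, placing the hydroxyl cis to it, while low temperature limits enolisation, and the minor trans isomer (also achiral) is to be removed by chromatography on triethylamine-deactivated silica.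

**Step 5**
Reactants: 12 cis-1,3-bis(2,4,5-trimethoxyphenyl)cyclobutan-1-ol
Product: 13 (S)-1,3-bis(2,4,5-trimethoxyphenyl)butan-1-one
Conditions: [Ir(cod)Cl]2 (2.5 mol %), (S)-DTBM-SEGPHOS (6 mol %), toluene, 70–100 °C, argon
Reagents that add atoms: none
Why: The tertiary O–H bond adds oxidatively to the monovalent iridium–bisphosphine complex to give a trivalent iridium alkoxide hydride, β-carbon elimination then breaks one of the two C1–CH2 ring bonds to leave the aryl ketone and a primary alkyl–iridium hydride, and C–H reductive elimination turns the severed CH2 into the C3 methyl group and returns monovalent iridium. The closest known reaction type is the iridium- or rhodium-bisphosphine-catalysed enantioselective ring opening of prochiral tert-cyclobutanols to β-methyl ketones. No ring is closed: the cyclobutane is opened, and release of its strain makes the cleavage irreversible. The new stereocentre C3 (S) arises because the two ring arms become different (one CH3, one CH2C(=O)Ar), and the arm that is cut is chosen by the chiral pocket of the axially chiral DTBM-SEGPHOS ligand around the iridium alkoxide. The step needs selectivity between the enantiotopic C1–C2 and C1–C4 bonds and reductive elimination faster than β-hydride loss at the benzylic C3–H; the mirror plane of 12, its single fixed cis relationship between oxygen and the 3-aryl group, the bulky ligand and the hydride already on iridium are what secure this. The medium is neutral, so the acid-labile tertiary benzylic alcohol and the electron-rich rings survive, and C3 of 13, being β to the carbonyl, cannot epimerise by enolisation.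

**Step 6**
Reactants: 13 (S)-1,3-bis(2,4,5-trimethoxyphenyl)butan-1-one
Product: 14 (1R,3S)-1,3-bis(2,4,5-trimethoxyphenyl)butan-1-ol (target)
Conditions: (S)-Me-CBS [(S)-tetrahydro-1-methyl-3,3-diphenyl-1H,3H-pyrrolo[1,2-c][1,3,2]oxazaborole] (20 mol %), BH3·SMe2, THF, −20 °C; then MeOH, aq. NaHCO3
Reagents that add atoms: none
Why: Corey–Bakshi–Shibata reduction, in which the oxazaborolidine–borane complex binds the ketone with the aryl group as the large substituent and delivers hydride to the Si face (the sense the (S)-catalyst shows with aryl alkyl ketones), should give the (R)-carbinol under reagent control regardless of the remote C3 centre, and the methanol quench with basic work-up avoids ionisation of the very electron-rich benzylic alcohol.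

**Compound list**

1 | 2,4,5-trimethoxybenzaldehyde | COc1cc(OC)c(C=O)cc1OC | starting material
2 | methyltriphenylphosphonium bromide | C[P+](c1ccccc1)(c1ccccc1)c1ccccc1.[Br-] | starting material
3 | methylenetriphenylphosphorane (ylide, formed in the flask, not isolated) | C=P(c1ccccc1)(c1ccccc1)c1ccccc1 | intermediate
4 | 2,4,5-trimethoxystyrene | COc1cc(OC)c(C=C)cc1OC | intermediate
5 | trichloroacetyl chloride | O=C(Cl)C(Cl)(Cl)Cl | starting material
6 | dichloroketene (formed in the flask, not isolated) | O=C=C(Cl)Cl | intermediate
7 | racemic 2,2-dichloro-3-(2,4,5-trimethoxyphenyl)cyclobutan-1-one | COc1cc(OC)c(C2CC(=O)C2(Cl)Cl)cc1OC | intermediate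
8 | 2-chloro-3-(2,4,5-trimethoxyphenyl)cyclobutan-1-one (stereoisomer mixture, formed in the flask, not isolated) | COc1cc(OC)c(C2CC(=O)C2Cl)cc1OC | intermediate
9 | 3-(2,4,5-trimethoxyphenyl)cyclobutan-1-one (achiral) | COc1cc(OC)c(C2CC(=O)C2)cc1OC | intermediate
10 | 1-bromo-2,4,5-trimethoxybenzene | COc1cc(OC)c(Br)cc1OC | starting material
11 | (2,4,5-trimethoxyphenyl)lithium (formed in the flask, not isolated) | COc1cc(OC)c([Li])cc1OC | intermediate
12 | cis-1,3-bis(2,4,5-trimethoxyphenyl)cyclobutan-1-ol, hydroxyl cis to the 3-aryl group, achiral | COc1cc(OC)c([C@]2(O)C[C@@H](c3cc(OC)c(OC)cc3OC)C2)cc1OC | intermediate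
13 | (S)-1,3-bis(2,4,5-trimethoxyphenyl)butan-1-one | COc1cc(OC)c(C(=O)C[C@H](C)c2cc(OC)c(OC)cc2OC)cc1OC | intermediate
14 | (1R,3S)-1,3-bis(2,4,5-trimethoxyphenyl)butan-1-ol | COc1cc(OC)c([C@H](O)C[C@H](C)c2cc(OC)c(OC)cc2OC)cc1OC | target

**Step count**

Total step count: 6.
Longest linear sequence: 6 steps (1 → 4 → 7 → 9 → 12 → 13 → 14); bromide 10 enters at step 4 as purchased.

**Steps most likely to fail**

Step 5. The ligand may discriminate poorly between the two enantiotopic ring bonds when C3 carries a hydrogen instead of a fourth carbon substituent. β-Hydride loss at the benzylic C3–H may compete with reductive elimination, and the tertiary benzylic alcohol may ionise or dehydrate on heating. The fallback gives up the ring opening and sets C3 by conjugate addition. It sets out from bromide 10: lithiation to 11 (n-BuLi, THF, −78 °C) and acylation with (E)-N-methoxy-N-methylbut-2-enamide should give (E)-1-(2,4,5-trimethoxyphenyl)but-2-en-1-one F1. Rhodium-catalysed asymmetric 1,4-addition (Hayashi–Miyaura reaction) of commercial (2,4,5-trimethoxyphenyl)boronic acid to F1 with [Rh(OH)((R)-binap)]2 in dioxane/H2O at 35–50 °C, the BINAP enantiomer being chosen to deliver S, then rejoins the route at ketone 13.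

Step 2. ZnCl2 may trigger cationic oligomerisation of the very electron-rich styrene, and the donor-substituted dichlorocyclobutanone may decompose by ring opening during isolation. The fallback replaces the ketene by a keteniminium salt and sets out from styrene 4. N,N-Dimethylacetamide, Tf2O and 2,4,6-collidine in 1,2-dichloroethane generate N,N-dimethylketeniminium trifluoromethanesulfonate F2. Its [2+2] cycloaddition with 4 at reflux should give N,N-dimethyl-3-(2,4,5-trimethoxyphenyl)cyclobutan-1-iminium trifluoromethanesulfonate F3. Hydrolysis with aqueous NaHCO3 comes back to the route at cyclobutanone 9, bypassing 7 and step 3.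

Step 6. The boron-bound, strongly donor-substituted benzylic alkoxide may ionise and be reduced further to the methylene compound. The ortho-methoxy group may compete for boron and erode face selectivity, and traces of acid during isolation may cause dehydration or Friedel–Crafts cyclisation onto the second ring. The fallback is a boron-free asymmetric transfer hydrogenation (Noyori–Ikariya type) running directly from ketone 13 to target 14. RuCl[(R,R)-TsDPEN](p-cymene) with HCO2Na in H2O/MeOH at 40 °C delivers hydride by an outer-sphere pathway under near-neutral conditions, and the (R,R)-catalyst is the one that gives (R)-carbinols from aryl alkyl ketones. This fallback makes no new compound (entry F0).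

**Further compounds**

F1 | step 5 | (E)-1-(2,4,5-trimethoxyphenyl)but-2-en-1-one | COc1cc(OC)c(C(=O)/C=C/C)cc1OC
F2 | step 2 | N,N-dimethylketeniminium trifluoromethanesulfonate | C=C=[N+](C)C.[O-]S(=O)(=O)C(F)(F)F
F3 | step 2 | N,N-dimethyl-3-(2,4,5-trimethoxyphenyl)cyclobutan-1-iminium trifluoromethanesulfonate | COc1cc(OC)c(C2CC(=[N+](C)C)C2)cc1OC.[O-]S(=O)(=O)C(F)(F)F
F0 | step 6 | none | none
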